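The target has a twofold axis through the ring oxygen and the midpoint of the C3–C4 bond of the oxolane, and each exocyclic carbinol carbon stands in a 1,3-relationship to a ring CH2–O carbon (C2 or C5). Once C2 and C5 are raised to the acyl level, the bond from each carbinol carbon to C3 or C4 is a syn-aldol bond. The key step is therefore a one-pot double Evans aldol: the bis(boron enolate) of a succinyl bis(oxazolidinone) adds to two molecules of O-silylated vanillin, joining three components and setting all four stereocentres under auxiliary control. Silylation, reductive auxiliary removal, Mitsunobu ring closure and desilylation complete the route.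

Key step: step 2

Remark: aldehyde 4 is taken as a catalogue compound. The two backbone centres are S in the imide series and R from diol 10 onward only because the CIP priorities change; no inversion occurs (TBS = tert-butyldimethylsilyl). Steps 1 and 2 each consume two equivalents of one reactant (1 and 4 respectively); the second equivalent is entered under "Reagents that add atoms".

Step 1
Reactants: 1 (S)-4-benzyl-1,3-oxazolidin-2-one; 2 succinyl chloride
Product: 3 1,4-bis[(4S)-4-benzyl-2-oxo-1,3-oxazolidin-3-yl]butane-1,4-dione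
Conditions: 1 (2.05 equiv), n-BuLi (2.0 equiv), THF, −78 °C; then 2 (1.0 equiv), −78 → 0 °C
Reagents that add atoms: (S)-4-benzyl-1,3-oxazolidin-2-one (second equivalent of 1), O=C1N[C@@H](Cc2ccccc2)CO1
Why: Standard N-acylation of a lithiated oxazolidinone by an acid chloride, here with two equivalents of lithiated 1 at the two ends of the diacid chloride; no new stereocentre is formed and the auxiliary centre is untouched.

Step 2
Reactants: 3 1,4-bis[(4S)-4-benzyl-2-oxo-1,3-oxazolidin-3-yl]butane-1,4-dione; 4 4-(tert-butyldimethylsilyloxy)-3-methoxybenzaldehyde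
Product: 8 (2S,3S)-1,4-bis[(4S)-4-benzyl-2-oxo-1,3-oxazolidin-3-yl]-2,3-bis{(S)-hydroxy[3-methoxy-4-(tert-butyldimethylsilyloxy)phenyl]methyl}butane-1,4-dione, via bis(dibutylboron) dienolate 5 (not isolated), via mono-adduct boron aldolate 6 (not isolated), via bis(boron aldolate) 7 (not isolated)
Conditions: Bu2BOTf (2.4 equiv), i-Pr2NEt (2.8 equiv), CH2Cl2, 0 °C; then 4 (2.5 equiv), −78 → 0 °C; work-up pH 7 phosphate buffer, MeOH, 30% H2O2, 0 °C
Reagents that add atoms: 4-(tert-butyldimethylsilyloxy)-3-methoxybenzaldehyde (second equivalent of 4), COc1cc(C=O)ccc1O[Si](C)(C)C(C)(C)C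
Why: Soft enolisation of both imide termini with Bu2BOTf and i-Pr2NEt should give the Z,Z-configured bis(boron enolate) 5 (a 1,4-dioxygenated diene), and each enolate then adds to one molecule of 4 through a closed chair (Zimmerman–Traxler) transition state in which boron binds the enolate and aldehyde oxygens, giving 6 and then 7. The closest known reaction is the Evans boron-mediated syn-aldol of N-acyloxazolidinones, established for succinate-derived imides and aromatic aldehydes; here it is run at both ends of one C4 unit. No ring is closed in this step. The two backbone centres (later C3 and C4 of the oxolane) are set by the (S)-4-benzyl groups, which shield one enolate face in the dipole-minimised conformation, and the two carbinol centres are set by the Z-enolate geometry through the chair (syn relationship), so all four new centres should be S. The step needs the same facial sense in both additions (C2-symmetric product, not meso) and complete double addition; the first is secured because two identical auxiliaries each control their own enolate, the second by the excess of boron triflate and aldehyde. The bis(aldolate) 7 keeps both carbinol oxygens on boron until the cold oxidative work-up, which protects them from adding to the remote imide carbonyls.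

Step 3
Reactants: 8 (2S,3S)-1,4-bis[(4S)-4-benzyl-2-oxo-1,3-oxazolidin-3-yl]-2,3-bis{(S)-hydroxy[3-methoxy-4-(tert-butyldimethylsilyloxy)phenyl]methyl}butane-1,4-dione
Product: 9 (2S,3S)-1,4-bis[(4S)-4-benzyl-2-oxo-1,3-oxazolidin-3-yl]-2,3-bis{(S)-(tert-butyldimethylsilyloxy)[3-methoxy-4-(tert-butyldimethylsilyloxy)phenyl]methyl}butane-1,4-dione
Conditions: crude 8, TBSOTf (2.5 equiv), 2,6-lutidine (4 equiv), CH2Cl2, −78 → 0 °C
Reagents that add atoms: tert-butyldimethylsilyl triflate, CC(C)(C)[Si](C)(C)OS(=O)(=O)C(F)(F)F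
Why: O-Silylation of an aldol adduct with a silyl triflate and a hindered pyridine base is fast at low temperature, should outrun addition of the carbinol oxygens to the γ-imide carbonyls, and touches no stereocentre.

Step 4
Reactants: 9 (2S,3S)-1,4-bis[(4S)-4-benzyl-2-oxo-1,3-oxazolidin-3-yl]-2,3-bis{(S)-(tert-butyldimethylsilyloxy)[3-methoxy-4-(tert-butyldimethylsilyloxy)phenyl]methyl}butane-1,4-dione
Product: 10 (2R,3R)-2,3-bis{(S)-(tert-butyldimethylsilyloxy)[3-methoxy-4-(tert-butyldimethylsilyloxy)phenyl]methyl}butane-1,4-diol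
Conditions: LiBH4, MeOH (2.2 equiv), THF, 0 °C → rt
Reagents that add atoms: none
Why: Reductive cleavage of N-acyloxazolidinones with LiBH4 should convert both exocyclic carbonyls into primary alcohols and release the auxiliary, the silyl ethers being inert and the backbone centres not being enolised under these conditions.

Step 5
Reactants: 10 (2R,3R)-2,3-bis{(S)-(tert-butyldimethylsilyloxy)[3-methoxy-4-(tert-butyldimethylsilyloxy)phenyl]methyl}butane-1,4-diol
Product: 11 (3R,4R)-3,4-bis{(S)-(tert-butyldimethylsilyloxy)[3-methoxy-4-(tert-butyldimethylsilyloxy)phenyl]methyl}oxolane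
Conditions: PPh3, DIAD, THF, 0 °C → rt
Reagents that add atoms: none
Why: Mitsunobu cyclodehydration of a 1,4-diol, in which one primary hydroxyl becomes an oxyphosphonium leaving group and is displaced by the other in a 5-exo-tet closure at CH2, so no stereocentre is involved and the silylated benzylic oxygens cannot compete.

Step 6
Reactants: 11 (3R,4R)-3,4-bis{(S)-(tert-butyldimethylsilyloxy)[3-methoxy-4-(tert-butyldimethylsilyloxy)phenyl]methyl}oxolane
Product: 12 (3R,4R)-3,4-bis[(S)-hydroxy(4-hydroxy-3-methoxyphenyl)methyl]oxolane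
Conditions: Bu4NF, AcOH, THF, 0 °C → rt
Reagents that add atoms: none
Why: Fluoride should cleave the two aryl and the two benzylic silyl ethers in one global desilylation, the acetic acid buffer keeping the phenols protonated so that neither quinone methide formation nor epimerisation of the benzylic carbinols is expected.

Compound list
1 | (S)-4-benzyl-1,3-oxazolidin-2-one | O=C1N[C@@H](Cc2ccccc2)CO1 | starting material
2 | succinyl chloride (butanedioyl dichloride) | O=C(Cl)CCC(Cl)=O | starting material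
3 | 1,4-bis[(4S)-4-benzyl-2-oxo-1,3-oxazolidin-3-yl]butane-1,4-dione | O=C(CCC(=O)N1[C@@H](Cc2ccccc2)COC1=O)N1[C@@H](Cc2ccccc2)COC1=O | intermediate
4 | 4-(tert-butyldimethylsilyloxy)-3-methoxybenzaldehyde (O-TBS vanillin) | COc1cc(C=O)ccc1O[Si](C)(C)C(C)(C)C | starting material
5 | (1Z,3Z)-1,4-bis[(4S)-4-benzyl-2-oxo-1,3-oxazolidin-3-yl]-1,4-bis(dibutylboryloxy)buta-1,3-diene | CCCCB(CCCC)O/C(=C\C=C(/OB(CCCC)CCCC)N1[C@@H](Cc2ccccc2)COC1=O)N1[C@@H](Cc2ccccc2)COC1=O | intermediate
6 | mono-adduct: O-dibutylboryl syn-aldolate at one terminus (S carbinol, S backbone centre), Z boron enolate at the other | COc1cc([C@@H](OB(CCCC)CCCC)[C@@H](C(=O)N2[C@@H](Cc3ccccc3)COC2=O)/C=C(\OB(CCCC)CCCC)N2[C@@H](Cc3ccccc3)COC2=O)ccc1O[Si](C)(C)C(C)(C)C | intermediate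
7 | bis(O-dibutylboryl) aldolate of 8 | COc1cc([C@@H](OB(CCCC)CCCC)[C@@H](C(=O)N2[C@@H](Cc3ccccc3)COC2=O)[C@H](C(=O)N2[C@@H](Cc3ccccc3)COC2=O)[C@H](OB(CCCC)CCCC)c2ccc(O[Si](C)(C)C(C)(C)C)c(OC)c2)ccc1O[Si](C)(C)C(C)(C)C | intermediate
8 | (2S,3S)-1,4-bis[(4S)-4-benzyl-2-oxo-1,3-oxazolidin-3-yl]-2,3-bis{(S)-hydroxy[3-methoxy-4-(tert-butyldimethylsilyloxy)phenyl]methyl}butane-1,4-dione | COc1cc([C@@H](O)[C@@H](C(=O)N2[C@@H](Cc3ccccc3)COC2=O)[C@H](C(=O)N2[C@@H](Cc3ccccc3)COC2=O)[C@H](O)c2ccc(O[Si](C)(C)C(C)(C)C)c(OC)c2)ccc1O[Si](C)(C)C(C)(C)C | intermediate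
9 | (2S,3S)-1,4-bis[(4S)-4-benzyl-2-oxo-1,3-oxazolidin-3-yl]-2,3-bis{(S)-(tert-butyldimethylsilyloxy)[3-methoxy-4-(tert-butyldimethylsilyloxy)phenyl]methyl}butane-1,4-dione | COc1cc([C@@H](O[Si](C)(C)C(C)(C)C)[C@@H](C(=O)N2[C@@H](Cc3ccccc3)COC2=O)[C@H](C(=O)N2[C@@H](Cc3ccccc3)COC2=O)[C@H](O[Si](C)(C)C(C)(C)C)c2ccc(O[Si](C)(C)C(C)(C)C)c(OC)c2)ccc1O[Si](C)(C)C(C)(C)C | intermediate
10 | (2R,3R)-2,3-bis{(S)-(tert-butyldimethylsilyloxy)[3-methoxy-4-(tert-butyldimethylsilyloxy)phenyl]methyl}butane-1,4-diol | COc1cc([C@@H](O[Si](C)(C)C(C)(C)C)[C@@H](CO)[C@H](CO)[C@H](O[Si](C)(C)C(C)(C)C)c2ccc(O[Si](C)(C)C(C)(C)C)c(OC)c2)ccc1O[Si](C)(C)C(C)(C)C | intermediate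
11 | (3R,4R)-3,4-bis{(S)-(tert-butyldimethylsilyloxy)[3-methoxy-4-(tert-butyldimethylsilyloxy)phenyl]methyl}oxolane | COc1cc([C@@H](O[Si](C)(C)C(C)(C)C)[C@H]2COC[C@@H]2[C@H](O[Si](C)(C)C(C)(C)C)c2ccc(O[Si](C)(C)C(C)(C)C)c(OC)c2)ccc1O[Si](C)(C)C(C)(C)C | intermediate
12 | (3R,4R)-3,4-bis[(S)-hydroxy(4-hydroxy-3-methoxyphenyl)methyl]oxolane | COc1cc([C@@H](O)[C@H]2COC[C@@H]2[C@H](O)c2ccc(O)c(OC)c2)ccc1O | target

Total step count: 6
Longest linear sequence: 6 steps (1 → 3 → 8 → 9 → 10 → 11 → 12)

Steps most likely to fail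

Step 2 (key step): the second enolisation, at the carbon next to the first boron enolate, or the second addition next to the newly branched centre may stall, leaving mono-adduct and eroding the C2-selective double addition. The fallback replaces the one-pot bidirectional reaction by two separate auxiliary-controlled aldol reactions on a mono-imide with a masked second carboxyl. Setting out from 1, N-acylation with pent-4-enoyl chloride (n-BuLi, THF, −78 °C) should give (S)-4-benzyl-3-(pent-4-enoyl)-1,3-oxazolidin-2-one F1. Its boron aldol with 4 (Bu2BOTf, i-Pr2NEt, CH2Cl2) should give the syn-aldol adduct F2, which has no acyl group able to capture the carbinol, and silylation (TBSOTf, 2,6-lutidine) should give the silyl ether F3. Cleavage of the vinyl group (OsO4 cat., NaIO4, 2,6-lutidine, dioxane/H2O) should give the aldehyde F4, and chlorite oxidation (NaClO2, NaH2PO4, 2-methylbut-2-ene, t-BuOH/H2O) the carboxylic acid F5. Activation (t-BuCOCl, Et3N, THF) should give the mixed pivalic anhydride F6, and its reaction with lithiated 1 the mono-adduct bis(imide) F7. A second boron aldol with 4, now at the only unbranched α-carbon, should give the hydroxy adduct F8, and silylation under the step 3 conditions returns to the route at 9.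

Step 3: a carbinol oxygen of 8 may add to the remote (γ) imide carbonyl before it is silylated, closing a γ-lactone and expelling the auxiliary. The fallback never frees the carbinols while an imide is present. Setting out from 3 and 4, the aldol of step 2 is run as described, but LiBH4 in THF is added to the cold solution of 7 before any protic work-up; this should reduce both imides and give, after oxidative work-up, the tetraol F9. Selective esterification of the two primary hydroxyls (t-BuCOCl, pyridine, CH2Cl2, 0 °C) should give the bis(pivalate) F10, and silylation of the benzylic hydroxyls (TBSOTf, 2,6-lutidine) the silylated bis(pivalate) F11. Reductive removal of the pivalates (i-Bu2AlH, CH2Cl2, −78 °C) returns to the route at 10.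

Step 4: in the hindered β-silyloxy imides, hydride may attack the ring carbonyl of the auxiliary and open the oxazolidinone instead of releasing it. The fallback transfers the acyl groups to sulfur before reduction. Setting out from 9, LiSEt (EtSH, n-BuLi, THF, 0 °C) should exchange both auxiliaries to give the bis(S-ethyl thioester) F12, and reduction of the thioesters (LiBH4, THF) returns to the route at 10.

Further compounds
F1 | step 2 | (S)-4-benzyl-3-(pent-4-enoyl)-1,3-oxazolidin-2-one | C=CCCC(=O)N1[C@@H](Cc2ccccc2)COC1=O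
F2 | step 2 | (4S)-4-benzyl-3-[(2S)-2-{(S)-hydroxy[3-methoxy-4-(tert-butyldimethylsilyloxy)phenyl]methyl}pent-4-enoyl]-1,3-oxazolidin-2-one | COc1cc([C@@H](O)[C@H](CC=C)C(=O)N2[C@@H](Cc3ccccc3)COC2=O)ccc1O[Si](C)(C)C(C)(C)C
F3 | step 2 | O-TBS ether of F2 at the carbinol | COc1cc([C@@H](O[Si](C)(C)C(C)(C)C)[C@H](CC=C)C(=O)N2[C@@H](Cc3ccccc3)COC2=O)ccc1O[Si](C)(C)C(C)(C)C
F4 | step 2 | aldehyde from F3 (vinyl group cleaved to CH2–CHO) | COc1cc([C@@H](O[Si](C)(C)C(C)(C)C)[C@H](CC=O)C(=O)N2[C@@H](Cc3ccccc3)COC2=O)ccc1O[Si](C)(C)C(C)(C)C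
F5 | step 2 | carboxylic acid from F4 (CH2–CO2H) | COc1cc([C@@H](O[Si](C)(C)C(C)(C)C)[C@H](CC(=O)O)C(=O)N2[C@@H](Cc3ccccc3)COC2=O)ccc1O[Si](C)(C)C(C)(C)C
F6 | step 2 | mixed pivalic anhydride of F5 | COc1cc([C@@H](O[Si](C)(C)C(C)(C)C)[C@H](CC(=O)OC(=O)C(C)(C)C)C(=O)N2[C@@H](Cc3ccccc3)COC2=O)ccc1O[Si](C)(C)C(C)(C)C
F7 | step 2 | mono-adduct bis(imide): 3 carrying one (S)-(TBS-oxy)(aryl)methyl group at one backbone carbon (S) | COc1cc([C@@H](O[Si](C)(C)C(C)(C)C)[C@H](CC(=O)N2[C@@H](Cc3ccccc3)COC2=O)C(=O)N2[C@@H](Cc3ccccc3)COC2=O)ccc1O[Si](C)(C)C(C)(C)C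
F8 | step 2 | mono-O-TBS analogue of 8 (one benzylic carbinol free, one silylated) | COc1cc([C@@H](O[Si](C)(C)C(C)(C)C)[C@@H](C(=O)N2[C@@H](Cc3ccccc3)COC2=O)[C@H](C(=O)N2[C@@H](Cc3ccccc3)COC2=O)[C@H](O)c2ccc(O[Si](C)(C)C(C)(C)C)c(OC)c2)ccc1O[Si](C)(C)C(C)(C)C
F9 | step 3 | (2R,3R)-2,3-bis{(S)-hydroxy[3-methoxy-4-(tert-butyldimethylsilyloxy)phenyl]methyl}butane-1,4-diol | COc1cc([C@@H](O)[C@@H](CO)[C@H](CO)[C@H](O)c2ccc(O[Si](C)(C)C(C)(C)C)c(OC)c2)ccc1O[Si](C)(C)C(C)(C)C
F10 | step 3 | 1,4-bis(pivalate) of F9 | COc1cc([C@@H](O)[C@@H](COC(=O)C(C)(C)C)[C@H](COC(=O)C(C)(C)C)[C@H](O)c2ccc(O[Si](C)(C)C(C)(C)C)c(OC)c2)ccc1O[Si](C)(C)C(C)(C)C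
F11 | step 3 | 1,4-bis(pivalate) of 10 | COc1cc([C@@H](O[Si](C)(C)C(C)(C)C)[C@@H](COC(=O)C(C)(C)C)[C@H](COC(=O)C(C)(C)C)[C@H](O[Si](C)(C)C(C)(C)C)c2ccc(O[Si](C)(C)C(C)(C)C)c(OC)c2)ccc1O[Si](C)(C)C(C)(C)C
F12 | step 4 | bis(S-ethyl thioester) corresponding to 9 | COc1cc([C@@H](O[Si](C)(C)C(C)(C)C)[C@@H](C(=O)SCC)[C@H](C(=O)SCC)[C@H](O[Si](C)(C)C(C)(C)C)c2ccc(O[Si](C)(C)C(C)(C)C)c(OC)c2)ccc1O[Si](C)(C)C(C)(C)C
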